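Ring B is closed at its C5–C6 bond (eremophilane numbering: C5 = quaternary methyl-bearing ring-fusion carbon, C6 = ring-B methylene) by an anionic oxy-Cope rearrangement. The C8 ketone and a C3=C4 alkene (the later C3–O/C4–H centres) form the δ,ε-unsaturated-ketone retron, so the precursor is no decalin but a 2-vinylbicyclo[2.2.2]oct-5-en-2-ol whose tetrasubstituted alkene carries both future methyl groups. One operation forms C5–C6, cleaves the C3–C8 bridge bond, relays bridgehead chirality from a catalytic Diels–Alder reaction to C5 and releases a regiodefined C7–C8 enolate, trapped with acetone. Hydroboration anti to the C5 methyl then sets C3 and C4; C9 autoxidation gives the diosphenol.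

Key step: step 6

Remark on numbering: the decalin is numbered as an eremophilane (ring A: C1–C5 and C10; ring B: C5–C10; C14 = methyl on C5, C15 = methyl on C4, C11–C13 = isopropylidene carbons).

Assumption: the (5S)-imidazolidinone is taken to give the Diels–Alder adduct of step 3 with the same facial sense as with cyclohexa-1,3-diene and acrolein; if the sense were opposite, the (5R)-catalyst would be used.

Step 1
Reactants: 1 2-methylcyclohex-2-en-1-one
Product: 3 6-methylcyclohexa-1,5-dien-1-yl trifluoromethanesulfonate, via lithium dienolate 2 (not isolated)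
Conditions: LiN(iPr)2, THF, −78 °C; PhNTf2, −78 → 0 °C; aq. NH4Cl
Reagents that add atoms: N-phenylbis(trifluoromethanesulfonimide), O=S(=O)(N(c1ccccc1)S(=O)(=O)C(F)(F)F)C(F)(F)F
Why: Kinetic α′-deprotonation of the enone gives the cross-conjugated dienolate, whose O-sulfonylation (enol triflate formation) fixes the 1,3-diene with the triflate on an inner diene carbon.

Step 2
Reactants: 3 6-methylcyclohexa-1,5-dien-1-yl trifluoromethanesulfonate
Product: 4 2,3-dimethylcyclohexa-1,3-diene
Conditions: MeMgBr, Fe(acac)3 (5 mol %), THF/NMP, −30 → 0 °C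
Reagents that add atoms: methylmagnesium bromide, C[Mg]Br
Why: Iron-catalysed Kumada-type cross-coupling of an alkenyl triflate with a methyl Grignard reagent should exchange OTf for CH3 without moving the diene.

Step 3
Reactants: 4 2,3-dimethylcyclohexa-1,3-diene; 5 acrolein
Product: 6 (1S,2R,4R)-5,6-dimethylbicyclo[2.2.2]oct-5-ene-2-carbaldehyde (endo)
Conditions: (5S)-5-benzyl-2,2,3-trimethylimidazolidin-4-one hydrochloride (10 mol %; first-generation MacMillan catalyst), MeOH/H2O, rt; chromatographic removal of the minor exo adduct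
Reagents that add atoms: none
Why: Iminium-catalysed asymmetric Diels–Alder reaction: the benzyl group of the catalyst shields one face of the acrolein iminium ion, so the C2-symmetric diene (no regiochemical issue) should add endo to the open face and set both bridgehead centres; the exo adduct is removed because it would lead to the enantiomeric ketone.

Step 4
Reactants: 6 (1S,2R,4R)-5,6-dimethylbicyclo[2.2.2]oct-5-ene-2-carbaldehyde
Product: 7 (1R,4R)-5,6-dimethylbicyclo[2.2.2]oct-5-en-2-one
Conditions: O2 (1 atm), Cu(OAc)2 (cat.), 2,2′-bipyridine, DABCO, DMF, 40–70 °C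
Reagents that add atoms: dioxygen, O=O
Why: Copper-catalysed aerobic oxidative deformylation of an α-branched aldehyde (via its enol or enamine and an α-hydroperoxide) should give the ketone and formic acid, and the bridgehead centres cannot epimerise.

Step 5
Reactants: 7 (1R,4R)-5,6-dimethylbicyclo[2.2.2]oct-5-en-2-one; 8 vinylmagnesium bromide
Product: 9 (1R,2R,4R)-2-ethenyl-5,6-dimethylbicyclo[2.2.2]oct-5-en-2-ol (vinyl syn to the C5=C6 bridge)
Conditions: CeCl3 (anhydrous), THF, −78 °C; aq. NH4Cl
Reagents that add atoms: none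
Why: Organocerium 1,2-addition (suppresses enolisation) from the carbonyl face next to the flat C5=C6 bridge, which is more open than the face next to the CH2–CH2 bridge (the methyl groups lie in the alkene plane), should place the vinyl group syn to the alkene as the rearrangement requires.

Step 6
Reactants: 9 (1R,2R,4R)-2-ethenyl-5,6-dimethylbicyclo[2.2.2]oct-5-en-2-ol; 10 acetone
Product: 14 (5S,10R)-11-hydroxyeremophil-3-en-8-one (cis-fused; C7 epimers), via potassium alkoxide 11 (not isolated), via potassium enolate 12 (not isolated), via chlorozinc enolate 13 (not isolated)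
Conditions: KN(SiMe3)2, 18-crown-6, THF, 0 → 40 °C; ZnCl2, −78 °C; acetone, −78 → −40 °C; aq. NH4Cl
Reagents that add atoms: none
Why: Deprotonation gives alkoxide 11, whose 1,5-diene (C6=C7–C8(O−)–C3–C4=C5) undergoes an anionic oxy-Cope [3,3]-sigmatropic rearrangement, the known behaviour of 2-vinylbicyclo[2.2.2]oct-5-en-2-olates, in which the C3–C8 σ bond breaks as the C5–C6 σ bond forms to give enolate 12. Ring B (C5–C6–C7–C8–C9–C10) is thus closed in a pericyclic, suprafacial mode through the boat transition state that the bicyclic frame enforces, not by a polar or radical cyclisation. The new quaternary centre C5 is controlled by the bridgehead centres from step 3, because C6 can only reach the face of the C4=C5 alkene that faces the carbinol bridge, which gives the cis-fused product with C5 in the configuration of the target. The step needs the vinyl group syn to the C4=C5 bridge (secured in step 5) and charge acceleration (K+ sequestered by 18-crown-6) to overcome the hindrance of the tetrasubstituted alkene. The enolate is born regiospecifically at C7–C8, so transmetalation to zinc and aldol addition to acetone should place the three-carbon unit at C7 and not at C9. The C7 configuration of 14 is of no consequence, since it is removed in step 7.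

Step 7
Reactants: 14 (5S,10R)-11-hydroxyeremophil-3-en-8-one
Product: 16 (5S,10R)-eremophila-3,7(11)-dien-8-one (cis-fused), via tertiary mesylate 15 (not isolated)
Conditions: MsCl, Et3N, CH2Cl2, 0 °C; DBU, rt
Reagents that add atoms: none
Why: Sulfene mesylation of the tertiary aldol and base-induced E1cB elimination (aldol condensation) should give the conjugated tetrasubstituted exocyclic enone and remove the C7 centre.

Step 8
Reactants: 16 (5S,10R)-eremophila-3,7(11)-dien-8-one
Product: 19 (5R)-9-hydroxyeremophila-3,7(11),9-trien-8-one, via lithium enolate 17 (not isolated), via lithium hydroperoxide 18 (not isolated)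
Conditions: LiN(SiMe3)2 (2.2 equiv), THF, −78 °C; O2, −78 → 0 °C; aq. NH4Cl
Reagents that add atoms: dioxygen, O=O
Why: Kinetic enolisation can only occur towards C9 (C7 carries no hydrogen), autoxidation of the enolate gives the 9-hydroperoxide, which loses hydroxide to the 8,9-dione, and this enolises towards C10 (diosphenol formation by enolate autoxidation), which erases the ring-fusion centre C10.

Step 9
Reactants: 19 (5R)-9-hydroxyeremophila-3,7(11),9-trien-8-one
Product: 20 (5R)-9-(triisopropylsilyloxy)eremophila-3,7(11),9-trien-8-one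
Conditions: iPr3SiCl, imidazole, DMF, rt
Reagents that add atoms: chlorotri(propan-2-yl)silane, CC(C)[Si](Cl)(C(C)C)C(C)C
Why: O-Silylation of the acidic enol, the only hydroxyl group present, masks the diosphenol for the borane and acylation steps.

Step 10
Reactants: 20 (5R)-9-(triisopropylsilyloxy)eremophila-3,7(11),9-trien-8-one
Product: 22 (3R,4R,5R)-3-hydroxy-9-(triisopropylsilyloxy)eremophila-7(11),9-dien-8-one, via C3 alkylborane 21 (not isolated)
Conditions: BH3·THF, THF, 0 °C; 30 % H2O2, pH 7 phosphate buffer (KH2PO4/Na2HPO4), 0 °C → rt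
Reagents that add atoms: hydrogen peroxide, OO
Why: Hydroboration–oxidation: with C10 now trigonal the C5 methyl is axial on ring A, so borane should add to C3=C4 syn from the opposite face with boron on the less substituted C3, setting C3–O and C4–H together (C4 methyl cis to the C5 methyl, C3–O trans to it), while the cross-conjugated C8 carbonyl, flanked by two fully substituted sp2 carbons, and the tetrasubstituted alkenes react more slowly.

Step 11
Reactants: 23 angelic acid; 24 propargyl alcohol
Product: 26 prop-2-yn-1-yl (Z)-2-methylbut-2-enoate, via mixed anhydride 25 (not isolated)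
Conditions: 2,4,6-trichlorobenzoyl chloride, Et3N, toluene, rt; then 24, 60 °C
Reagents that add atoms: none
Why: Yamaguchi esterification through the mixed anhydride, run without DMAP so that the Z (angelate) geometry is not isomerised to the tiglate.

Step 12
Reactants: 26 prop-2-yn-1-yl (Z)-2-methylbut-2-enoate
Product: 28 tert-butyl 4-{[(Z)-2-methylbut-2-enoyl]oxy}but-2-ynoate, via lithium acetylide 27 (not isolated)
Conditions: LiN(SiMe3)2, THF, −78 °C; Boc2O, −78 → −20 °C; aq. NH4Cl
Reagents that add atoms: di-tert-butyl dicarbonate, CC(C)(C)OC(=O)OC(=O)OC(C)(C)C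
Why: Deprotonation of the terminal alkyne (kinetically far faster than vinylogous enolisation of the angelate) and C-acylation of the acetylide with Boc2O should give the tert-butyl ynoate.

Step 13
Reactants: 28 tert-butyl 4-{[(Z)-2-methylbut-2-enoyl]oxy}but-2-ynoate
Product: 30 tert-butyl (Z)-3-methyl-4-{[(Z)-2-methylbut-2-enoyl]oxy}but-2-enoate, via alkenylcuprate 29 (not isolated)
Conditions: Me2CuLi (from CuI and MeLi), THF, −78 °C; MeOH, −78 °C; aq. NH4Cl
Reagents that add atoms: lithium dimethylcuprate, C[Cu-]C.[Li+]
Why: Conjugate addition of Me2CuLi to the ynoate is a syn carbocupration, and protonation of the alkenylcuprate at −78 °C with retention puts CH3 and H cis, that is CH2O and CO2tBu cis (Z), while the less electrophilic angelate is left alone.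

Step 14
Reactants: 30 tert-butyl (Z)-3-methyl-4-{[(Z)-2-methylbut-2-enoyl]oxy}but-2-enoate
Product: 31 (Z)-3-methyl-4-{[(Z)-2-methylbut-2-enoyl]oxy}but-2-enoic acid
Conditions: CF3CO2H, CH2Cl2, 0 °C → rt
Reagents that add atoms: none
Why: Acidolysis of the tert-butyl ester (E1 loss of 2-methylpropene) should free the acid without touching the allylic angelate or either Z alkene.

Step 15
Reactants: 22 (3R,4R,5R)-3-hydroxy-9-(triisopropylsilyloxy)eremophila-7(11),9-dien-8-one; 31 (Z)-3-methyl-4-{[(Z)-2-methylbut-2-enoyl]oxy}but-2-enoic acid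
Product: 33 (3R,4R,5R)-8-oxo-9-(triisopropylsilyloxy)eremophila-7(11),9-dien-3-yl (Z)-3-methyl-4-{[(Z)-2-methylbut-2-enoyl]oxy}but-2-enoate, via mixed anhydride 32 (not isolated)
Conditions: 31, 2,4,6-trichlorobenzoyl chloride, Et3N, toluene, rt; then 22, DMAP, 0 °C → rt
Reagents that add atoms: none
Why: Yamaguchi esterification of the equatorial C3 alcohol, the only free hydroxyl group, with the mixed anhydride at low temperature to keep both Z alkenes.

Step 16
Reactants: 33 (3R,4R,5R)-8-oxo-9-(triisopropylsilyloxy)eremophila-7(11),9-dien-3-yl (Z)-3-methyl-4-{[(Z)-2-methylbut-2-enoyl]oxy}but-2-enoate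
Product: 34 (3R,4R,5R)-9-hydroxy-8-oxoeremophila-7(11),9-dien-3-yl (Z)-3-methyl-4-{[(Z)-2-methylbut-2-enoyl]oxy}but-2-enoate (CNP0228871.1)
Conditions: Bu4NF, AcOH, THF, 0 °C
Reagents that add atoms: none
Why: Fluoride-induced cleavage of the silyl enol ether, buffered with AcOH so that the esters and Z alkenes survive, should release the hydrogen-bonded diosphenol.

Compound list
1 | 2-methylcyclohex-2-en-1-one | CC1=CCCCC1=O | starting material
2 | lithium 2-methylcyclohexa-1,5-dien-1-olate (not isolated) | CC1=CCCC=C1[O-].[Li+] | intermediate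
3 | 6-methylcyclohexa-1,5-dien-1-yl trifluoromethanesulfonate | CC1=CCCC=C1OS(=O)(=O)C(F)(F)F | intermediate
4 | 2,3-dimethylcyclohexa-1,3-diene | CC1=CCCC=C1C | intermediate
5 | acrolein (prop-2-enal) | C=CC=O | starting material
6 | (1S,2R,4R)-5,6-dimethylbicyclo[2.2.2]oct-5-ene-2-carbaldehyde (endo: CHO syn to the C5=C6 bridge) | O=C[C@@H]1C[C@H]2CC[C@@H]1C(C)=C2C | intermediate
7 | (1R,4R)-5,6-dimethylbicyclo[2.2.2]oct-5-en-2-one | O=C1C[C@H]2CC[C@@H]1C(C)=C2C | intermediate
8 | vinylmagnesium bromide | C=C[Mg]Br | starting material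
9 | (1R,2R,4R)-2-ethenyl-5,6-dimethylbicyclo[2.2.2]oct-5-en-2-ol (vinyl syn to the C5=C6 bridge) | C=C[C@]1(O)C[C@H]2CC[C@@H]1C(C)=C2C | intermediate
10 | acetone | CC(C)=O | starting material
11 | potassium alkoxide of 9 (not isolated) | C=C[C@]1([O-])C[C@H]2CC[C@@H]1C(C)=C2C.[K+] | intermediate
12 | potassium (4aS,8aR)-4a,5-dimethyl-1,4,4a,7,8,8a-hexahydronaphthalen-2-olate (cis-fused C7=C8 enolate; not isolated) | [O-]C1=CC[C@]2(C)C(C)=CCC[C@@H]2C1.[K+] | intermediate
13 | chlorozinc enolate corresponding to 12 (not isolated) | Cl[Zn]OC1=CC[C@]2(C)C(C)=CCC[C@@H]2C1 | intermediate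
14 | (5S,10R)-11-hydroxyeremophil-3-en-8-one (cis-fused; C7 epimers) | CC(C)(O)C1C[C@]2(C)C(C)=CCC[C@@H]2CC1=O | intermediate
15 | 11-methanesulfonate of 14 (not isolated) | CC(C)(OS(C)(=O)=O)C1C[C@]2(C)C(C)=CCC[C@@H]2CC1=O | intermediate
16 | (5S,10R)-eremophila-3,7(11)-dien-8-one (cis-fused) | CC(C)=C1C[C@]2(C)C(C)=CCC[C@@H]2CC1=O | intermediate
17 | lithium C8=C9 enolate of 16 (not isolated) | CC(C)=C1C[C@]2(C)C(C)=CCC[C@@H]2C=C1[O-].[Li+] | intermediate
18 | lithium salt of the 9-hydroperoxide of 16 (C9 epimers; not isolated) | CC(C)=C1C[C@]2(C)C(C)=CCC[C@@H]2C(O[O-])C1=O.[Li+] | intermediate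
19 | (5R)-9-hydroxyeremophila-3,7(11),9-trien-8-one | CC(C)=C1C[C@]2(C)C(C)=CCCC2=C(O)C1=O | intermediate
20 | (5R)-9-(triisopropylsilyloxy)eremophila-3,7(11),9-trien-8-one | CC(C)=C1C[C@]2(C)C(C)=CCCC2=C(O[Si](C(C)C)(C(C)C)C(C)C)C1=O | intermediate
21 | C3 borane of 20 (B on C3 and H on C4 added syn, anti to the C5 methyl; not isolated) | B[C@@H]1CCC2=C(O[Si](C(C)C)(C(C)C)C(C)C)C(=O)C(=C(C)C)C[C@]2(C)[C@H]1C | intermediate
22 | (3R,4R,5R)-3-hydroxy-9-(triisopropylsilyloxy)eremophila-7(11),9-dien-8-one | O[C@@H]1CCC2=C(O[Si](C(C)C)(C(C)C)C(C)C)C(=O)C(=C(C)C)C[C@]2(C)[C@H]1C | intermediate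
23 | angelic acid, (Z)-2-methylbut-2-enoic acid | C/C=C(/C)C(=O)O | starting material
24 | propargyl alcohol (prop-2-yn-1-ol) | C#CCO | starting material
25 | angelic 2,4,6-trichlorobenzoic anhydride (not isolated) | C/C=C(/C)C(=O)OC(=O)c1c(Cl)cc(Cl)cc1Cl | intermediate
26 | prop-2-yn-1-yl (Z)-2-methylbut-2-enoate | C/C=C(/C)C(=O)OCC#C | intermediate
27 | lithium acetylide of 26 (not isolated) | C/C=C(/C)C(=O)OCC#[C-].[Li+] | intermediate
28 | tert-butyl 4-{[(Z)-2-methylbut-2-enoyl]oxy}but-2-ynoate | C/C=C(/C)C(=O)OCC#CC(=O)OC(C)(C)C | intermediate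
29 | lithium alkenyl(methyl)cuprate from syn addition to 28 (not isolated) | C/C=C(/C)C(=O)OC/C(C)=C(/[Cu-]C)C(=O)OC(C)(C)C.[Li+] | intermediate
30 | tert-butyl (Z)-3-methyl-4-{[(Z)-2-methylbut-2-enoyl]oxy}but-2-enoate | C/C=C(/C)C(=O)OC/C(C)=C\C(=O)OC(C)(C)C | intermediate
31 | (Z)-3-methyl-4-{[(Z)-2-methylbut-2-enoyl]oxy}but-2-enoic acid | C/C=C(/C)C(=O)OC/C(C)=C\C(=O)O | intermediate
32 | mixed anhydride of 31 with 2,4,6-trichlorobenzoic acid (not isolated) | C/C=C(/C)C(=O)OC/C(C)=C\C(=O)OC(=O)c1c(Cl)cc(Cl)cc1Cl | intermediate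
33 | (3R,4R,5R)-8-oxo-9-(triisopropylsilyloxy)eremophila-7(11),9-dien-3-yl (Z)-3-methyl-4-{[(Z)-2-methylbut-2-enoyl]oxy}but-2-enoate | C/C=C(/C)C(=O)OC/C(C)=C\C(=O)O[C@@H]1CCC2=C(O[Si](C(C)C)(C(C)C)C(C)C)C(=O)C(=C(C)C)C[C@]2(C)[C@H]1C | intermediate
34 | (3R,4R,5R)-9-hydroxy-8-oxoeremophila-7(11),9-dien-3-yl (Z)-3-methyl-4-{[(Z)-2-methylbut-2-enoyl]oxy}but-2-enoate (CNP0228871.1) | C/C=C(/C)C(=O)OC/C(C)=C\C(=O)O[C@@H]1CCC2=C(O)C(=O)C(=C(C)C)C[C@]2(C)[C@H]1C | target

Total step count: 16. Longest linear sequence: 12 steps (steps 1–10, 15 and 16); steps 11–14 make the side-chain acid.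

Steps most likely to fail

Step 6. The rearrangement itself should be fast, but trapping of the hindered enolate may stall through proton transfer from acetone or retro-aldol cleavage on warming. That would give the unsubstituted ketone and waste the regiochemical information. The fallback sets out from 9: the same KN(SiMe3)2/18-crown-6 rearrangement is quenched with Me3SiCl and the trimethylsilyl enol ether F1 is isolated. A Mukaiyama aldol addition of F1 to acetone (TiCl4, CH2Cl2, −78 °C) then comes back to the route at 14.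

Step 8. Over-oxidation (peroxide-induced cleavage of the C8–C9 dione) or incomplete loss of hydroxide from the hydroperoxide could erode the material balance. The fallback sets out from 16: the kinetic lithium enolate is hydroxylated with the Davis oxaziridine (2-(phenylsulfonyl)-3-phenyloxaziridine) to the 9-hydroxy ketone F2. Oxidation of F2 with Dess–Martin periodinane gives the dione, which enolises and so comes back to the route at 19.

Step 10. Competing 1,2-reduction of the C8 carbonyl by borane would cost chemoselectivity. The fallback sets out from 20: excess BH3·THF is used on purpose so that hydroboration and carbonyl reduction both go to completion, which after the same oxidative work-up gives the 3,8-diol F3. MnO2 (CH2Cl2, rt) then oxidises only the allylic C8 alcohol and comes back to the route at 22.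

Further compounds
F1 | step 6 | (4aS,8aR)-4a,5-dimethyl-2-(trimethylsilyloxy)-1,4,4a,7,8,8a-hexahydronaphthalene | C[Si](C)(C)OC1=CC[C@]2(C)C(C)=CCC[C@@H]2C1
F2 | step 8 | (5S)-9-hydroxyeremophila-3,7(11)-dien-8-one (cis-fused; C9 epimers) | CC(C)=C1C[C@]2(C)C(C)=CCC[C@@H]2C(O)C1=O
F3 | step 10 | (3R,4R,5R)-9-(triisopropylsilyloxy)eremophila-7(11),9-diene-3,8-diol (C8 epimers) | O[C@@H]1CCC2=C(O[Si](C(C)C)(C(C)C)C(C)C)C(O)C(=C(C)C)C[C@]2(C)[C@H]1C
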